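## The problem

Isochandalone is an achiral isoflavone (numbered O1, C2, C3, C4, C4a, C5 to C8, C8a; ring B primed). Ring A is a phloroglucinol whose three oxygens sit at C5 (OH), C7 (OH) and C8a (ring oxygen); it carries the prenyl group at C6 and the carbonyl carbon C4 at C4a. Ring B is a 2,2-dimethyl-2H-chromen-6-yl group on C3. There is no stereocenter, so the difficulty is regiochemical: C6 and C8 are both flanked by two oxygens, and any prenylation of a preformed phloroglucinol or 5,7-dihydroxychromone (direct, or by Claisen and Cope shifts) must tell them apart. The two isoprene units must also end in different states, an open prenyl group on ring A and a closed chromene on ring B, so one common late operation cannot deliver both. The prenyl group next to free phenols cyclises to a dimethylchroman under acid and does not survive hydrogenolysis or electrophilic oxidants. The chromene double bond is sensitive to acid, oxidants and ultraviolet light, and the 4-pyranone ring opens with hot hydroxide. Acid-labile or benzyl protection of ring A is therefore unattractive.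

The feature that makes the key step possible: C5(OH)–C6(prenyl)–C7(O)–C8(H) are four contiguous carbons of ring A that hang on the C4a=C8a edge of pyranone ring C. They map one to one onto a ketene carbonyl carbon (C5), the two carbons of a silyl ynol ether (C6, the nucleophilic carbon, bearing prenyl; C7 bearing oxygen) and the ketene CH (C8). C4a is a CH in a monocyclic 4-pyranone, so it can serve as the terminus of a 6π ring closure and then aromatise.

## Retrosynthesis

**Target 23 to silyl ether 22.** Only the O7–Si bond is cut. The C7 oxygen arrives from the alkyne as a triisopropylsilyl ether, so no protecting group is added on purpose. The forward step needs only fluoride, which spares the prenyl group, the chromene and the pyranone.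

**22 to diazo ketone 11 and siloxyalkyne 17 (through 18, 19, 20, 21).** Three ring A bonds are cut: C5–C4a, C5–C6 and C7–C8. Cutting the C3–C1' bond or the C6–prenyl bond instead would leave a complete prenylated phloroglucinol ring to be made, with its C6/C8 problem intact. This cut removes ring A altogether and fixes the positions of OH, prenyl and OSi by the polarity of the ynol ether. The precursors are a monocyclic pyranone carrying a diazoacetyl group and an acyclic seven-carbon alkyne. The forward reaction must deliver a photochemical Wolff rearrangement, a regioselective ketene/alkyne [2+2] cycloaddition, a 4π ring opening of the strained cyclobutenone 19 and a 6π closure onto pyranone C3.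

**17 to enyne 14, and 14 to prenyl bromide 12 and ethynylmagnesium bromide 13.** The O–C(sp) bond is cut first (oxygen transfer to the lithium acetylide 15 gives ynolate 16, which is silylated). The propargylic C–C bond is cut next (copper-catalysed allylic alkynylation). Both fragments are commodity chemicals, and the prenyl group is placed on the alkyne before any aromatic ring exists.

**11 to acid 9, and 9 to ester 8.** The bond between the future C8 (diazomethyl carbon) and the future C5 (carboxyl carbon) is cut. The forward step is acylation of a diazomethane equivalent by the mixed anhydride 10, which avoids strong acid and acid chlorides near the chromene. The acid comes from its methyl ester by cold saponification.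

**8 to boronate 4 and triflate 7.** The C3–C1' bond is cut at a stage where the electrophile is a simple pyranone triflate, not an elaborate iodochromone. The forward step is a Suzuki–Miyaura coupling. Ring C comes intact from comenic acid 5 (through ester 6 and triflate 7): its 5-OH marks where ring B is attached and its CO2H marks where ring A will grow.

**4 to bromide 3, and 3 to 4-bromophenol 1 and 3-methylbut-2-enal 2.** The C–B bond is cut (Miyaura borylation), then the O–C2 and C4–C4a bonds of the chromene (phenol/enal condensation with oxa-6π closure). The chromene is thus finished on a simple phenol, well away from the prenyl group.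

## Roads not taken

Alternative 1: The most obvious cut is the C3–C1' bond of the finished chromone. The forward key step is a Suzuki–Miyaura coupling of boronate 4 with 3-iodo-5,7-bis(methoxymethoxy)-6-prenylchromone A1, giving the protected isoflavone A2, followed by acid removal of the acetals. A1 would come from commercial 2,4,6-trihydroxyacetophenone by double protection, O-prenylation, a Claisen–Cope sequence near 200 °C, enaminone formation and iodocyclisation. The route is comparable in length, but it spends its steps on differentiating three phenols, relies on two consecutive sigmatropic shifts for the C6 position, and ends with an acid deprotection of A2 in which the prenyl group sits between two liberated phenols and can cyclise. The chosen plan needs no differentiation of ring A oxygens and ends with fluoride.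

Alternative 2: The biomimetic cut is the 1,2-aryl shift. A chalcone A3 would be made by aldol condensation of a protected prenylated phloroacetophenone with 2,2-dimethyl-2H-chromene-6-carbaldehyde. It would be rearranged oxidatively with Tl(NO3)3 or PhI(OAc)2 in methanol and cyclised to A2. The electrophilic oxidant (trivalent thallium or hypervalent iodine) needed for the aryl migration also attacks the electron-rich trisubstituted prenyl alkene and the chromene double bond. The regiochemical problem of ring A and the final acid deprotection remain as in Alternative 1.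

Alternative 3: The prenyl group could be introduced last, on the complete 5,7-dihydroxyisoflavone A4 (the target without its prenyl group). This would be done either by direct C-prenylation or by Claisen rearrangement of the 7-O-(1,1-dimethylallyl) ether A5. Both C6 and C8 of A4 are activated by the same two oxygens; direct alkylation also gives O-alkylation and double alkylation, and the shift from O7 in A5 can go to C8 as readily as to C6. The step is short on paper but leaves the central selectivity problem to chance and to separation of isomers. The chosen plan settles it by bond construction.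

Key step: step 10

Remark: the target has no stereocenter; intermediates 19 and 21 each carry one transient stereocenter, are racemic, and lose it on the way to 22.

## Route

Step 1
Reactants: 1 4-bromophenol; 2 3-methylbut-2-enal
Product: 3 6-bromo-2,2-dimethyl-2H-chromene
Conditions: PhB(OH)2 (1 equiv), AcOH, toluene, reflux (Dean–Stark)
Reagents that add atoms: none
Why: Boronic acid-templated ortho condensation of phenol and enal gives a benzodioxaborin that fragments to an ortho-quinone methide, which closes by oxa-6π electrocyclisation to the 2H-chromene; the para bromine makes both ortho positions equivalent.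

Step 2
Reactants: 3 6-bromo-2,2-dimethyl-2H-chromene
Product: 4 2-(2,2-dimethyl-2H-chromen-6-yl)-4,4,5,5-tetramethyl-1,3,2-dioxaborolane
Conditions: B2pin2, Pd(dppf)Cl2 (3 mol %), KOAc, 1,4-dioxane, 85 °C
Reagents that add atoms: bis(pinacolato)diboron, CC1(C)OB(OC1(C)C)B1OC(C)(C)C(C)(C)O1
Why: Miyaura borylation of an electron-rich aryl bromide; the weak base KOAc and the chromene double bond are compatible.

Step 3
Reactants: 5 comenic acid (5-hydroxy-4-oxo-4H-pyran-2-carboxylic acid)
Product: 6 methyl 5-hydroxy-4-oxo-4H-pyran-2-carboxylate
Conditions: MeOH, H2SO4 (cat.), reflux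
Reagents that add atoms: methanol, CO
Why: Fischer esterification; the enolic 5-OH is not etherified under these conditions and the pyranone ring is stable to acid.

Step 4
Reactants: 6 methyl 5-hydroxy-4-oxo-4H-pyran-2-carboxylate
Product: 7 methyl 4-oxo-5-(trifluoromethylsulfonyloxy)-4H-pyran-2-carboxylate
Conditions: Tf2O, pyridine, CH2Cl2, −20 → 0 °C
Reagents that add atoms: triflic anhydride, O=S(=O)(OS(=O)(=O)C(F)(F)F)C(F)(F)F
Why: O-sulfonylation of the acidic, phenol-like 5-hydroxyl of the hydroxypyranone, the standard activation of kojic-type pyranones for cross-coupling.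

Step 5
Reactants: 4 2-(2,2-dimethyl-2H-chromen-6-yl)-4,4,5,5-tetramethyl-1,3,2-dioxaborolane; 7 methyl 4-oxo-5-(trifluoromethylsulfonyloxy)-4H-pyran-2-carboxylate
Product: 8 methyl 5-(2,2-dimethyl-2H-chromen-6-yl)-4-oxo-4H-pyran-2-carboxylate
Conditions: Pd(PPh3)4 (5 mol %), K3PO4, 1,4-dioxane/H2O (20:1), 70 °C
Reagents that add atoms: none
Why: Suzuki–Miyaura coupling; the triflate alpha to the pyranone carbonyl undergoes fast oxidative addition to zerovalent palladium, and the nearly anhydrous phosphate medium spares the ester and the pyranone ring.

Step 6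
Reactants: 8 methyl 5-(2,2-dimethyl-2H-chromen-6-yl)-4-oxo-4H-pyran-2-carboxylate
Product: 9 5-(2,2-dimethyl-2H-chromen-6-yl)-4-oxo-4H-pyran-2-carboxylic acid
Conditions: LiOH·H2O (1.1 equiv), THF/H2O (3:1), 0 °C; then cold 1 M HCl to pH 3
Reagents that add atoms: lithium hydroxide, [Li+].[OH-]
Why: Saponification; the ester on C2 of the pyranone is activated by the ring oxygen and the conjugated ketone, so one equivalent of hydroxide at 0 °C should cleave it faster than it adds to the ring, and brief cold dilute acid does not harm the chromene.

Step 7
Reactants: 9 5-(2,2-dimethyl-2H-chromen-6-yl)-4-oxo-4H-pyran-2-carboxylic acid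
Product: 11 2-diazo-1-[5-(2,2-dimethyl-2H-chromen-6-yl)-4-oxo-4H-pyran-2-yl]ethan-1-one, via mixed carbonic anhydride 10 (not isolated)
Conditions: ClCO2Et, Et3N, THF, −15 °C; then Me3SiCHN2 (2 M in hexanes), MeCN, 0 °C → rt
Reagents that add atoms: trimethylsilyldiazomethane, C[Si](C)(C)C=[N+]=[N-]; ethyl chloroformate, CCOC(Cl)=O (its atoms stay only in intermediate 10)
Why: Acylation of a diazomethane equivalent by a mixed anhydride, the first stage of an Arndt–Eistert sequence; the diazo carbon attacks the more electrophilic pyranoyl carbonyl and the silyl group is lost to the ethyl carbonate leaving group, and no strong acid is released near the chromene.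

Step 8
Reactants: 12 1-bromo-3-methylbut-2-ene (prenyl bromide); 13 ethynylmagnesium bromide
Product: 14 5-methylhex-4-en-1-yne
Conditions: CuCl (5 mol %), THF, 0 → 40 °C
Reagents that add atoms: none
Why: Copper-catalysed coupling of an alkynyl Grignard reagent with an allylic bromide; substitution at the primary terminus is favoured because attack at the other end would build a quaternary carbon.

Step 9
Reactants: 14 5-methylhex-4-en-1-yne
Product: 17 triisopropyl[(5-methylhex-4-en-1-yn-1-yl)oxy]silane, via lithium acetylide 15 (not isolated), via lithium ynolate 16 (not isolated)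
Conditions: n-BuLi, THF, −78 °C; t-BuOOLi (from t-BuOOH and LiN(SiMe3)2), −78 → 0 °C; then i-Pr3SiOTf, −78 → 0 °C
Reagents that add atoms: tert-butyl hydroperoxide, CC(C)(C)OO; triisopropylsilyl triflate, CC(C)[Si](OS(=O)(=O)C(F)(F)F)(C(C)C)C(C)C; n-butyllithium, [Li]CCCC (lithium of 15 and 16 only)
Why: Electrophilic oxygen transfer from lithium tert-butyl peroxide to the acetylide gives the ynolate, which the bulky silyl triflate traps on oxygen; this is the established one-flask route from terminal alkynes to triisopropylsiloxyalkynes.

Step 10
Reactants: 11 2-diazo-1-[5-(2,2-dimethyl-2H-chromen-6-yl)-4-oxo-4H-pyran-2-yl]ethan-1-one; 17 triisopropyl[(5-methylhex-4-en-1-yn-1-yl)oxy]silane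
Product: 22 3-(2,2-dimethyl-2H-chromen-6-yl)-5-hydroxy-6-(3-methylbut-2-en-1-yl)-7-(triisopropylsilyloxy)-4H-chromen-4-one, via pyranylketene 18 (not isolated), via siloxycyclobutenone 19 (not isolated), via dienylketene 20 (not isolated), via cyclohexadienone 21 (not isolated)
Conditions: hν (450 nm LED), 17 (1.5 equiv), ClCH2CH2Cl (degassed), 20 °C; then 80 °C in the dark
Reagents that add atoms: none
Why: This is the Danheiser benzannulation in its photochemical form, the closest precedent being the aromatic annulation of vinyl and heteroaryl diazomethyl ketones with siloxyalkynes. Light absorbed by the diazo ketone expels N2 and the pyranyl group migrates (Wolff rearrangement) to give ketene 18. The nucleophilic prenyl-bearing carbon of 17 adds to the ketene carbonyl carbon and the oxygen-bearing carbon bonds to the ketene CH, so the polar stepwise [2+2] cycloaddition closes the four-membered ring of 19 in one regiochemical sense only. On heating, the strain of 19 drives a conrotatory 4π electrocyclic opening to dienylketene 20; the isomer with the pyranyl group cis to the ketene closes ring A by a thermal 6π electrocyclisation between the ketene carbon (C5) and pyranone C3 (C4a), while the other isomer can revert to 19. C4a is the only possible terminus because the other neighbour of C8a is the ring oxygen, and the doubly activated C4a–H of dienone 21 is then lost by enolisation to give the aromatic, hydrogen-bonded 5-hydroxy compound 22. No stereocenter survives (C4 of 19 and C4a of 21 are transient). The step needs three selectivities: the regiochemistry of the cycloaddition, secured by the O–C≡C polarisation; the chemoselectivity of the ketene, secured by the far higher nucleophilicity of the siloxyalkyne over the prenyl and chromene alkenes; and selective excitation, secured by irradiating in the visible tail of the diazo ketone where the chromene and the arylpyranone do not absorb.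

Step 11
Reactants: 22 3-(2,2-dimethyl-2H-chromen-6-yl)-5-hydroxy-6-(3-methylbut-2-en-1-yl)-7-(triisopropylsilyloxy)-4H-chromen-4-one
Product: 23 isochandalone, 3-(2,2-dimethyl-2H-chromen-6-yl)-5,7-dihydroxy-6-(3-methylbut-2-en-1-yl)-4H-chromen-4-one
Conditions: Bu4NF, AcOH (1:1), THF, 0 °C
Reagents that add atoms: none
Why: Fluoride cleavage of an aryl silyl ether; the acetic acid buffer keeps the medium near neutral, so neither the pyranone nor the prenyl/phenol pair is disturbed.

## Compound list

1 | 4-bromophenol | Oc1ccc(Br)cc1 | starting material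
2 | 3-methylbut-2-enal | CC(C)=CC=O | starting material
3 | 6-bromo-2,2-dimethyl-2H-chromene | CC1(C)C=Cc2cc(Br)ccc2O1 | intermediate
4 | 2-(2,2-dimethyl-2H-chromen-6-yl)-4,4,5,5-tetramethyl-1,3,2-dioxaborolane | CC1(C)C=Cc2cc(B3OC(C)(C)C(C)(C)O3)ccc2O1 | intermediate
5 | comenic acid (5-hydroxy-4-oxo-4H-pyran-2-carboxylic acid) | O=C(O)c1cc(=O)c(O)co1 | starting material
6 | methyl 5-hydroxy-4-oxo-4H-pyran-2-carboxylate | COC(=O)c1cc(=O)c(O)co1 | intermediate
7 | methyl 4-oxo-5-(trifluoromethylsulfonyloxy)-4H-pyran-2-carboxylate | COC(=O)c1cc(=O)c(OS(=O)(=O)C(F)(F)F)co1 | intermediate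
8 | methyl 5-(2,2-dimethyl-2H-chromen-6-yl)-4-oxo-4H-pyran-2-carboxylate | COC(=O)c1cc(=O)c(-c2ccc3c(c2)C=CC(C)(C)O3)co1 | intermediate
9 | 5-(2,2-dimethyl-2H-chromen-6-yl)-4-oxo-4H-pyran-2-carboxylic acid | O=C(O)c1cc(=O)c(-c2ccc3c(c2)C=CC(C)(C)O3)co1 | intermediate
10 | ethyl carbonic 5-(2,2-dimethyl-2H-chromen-6-yl)-4-oxo-4H-pyran-2-carboxylic anhydride (not isolated) | CCOC(=O)OC(=O)c1cc(=O)c(-c2ccc3c(c2)C=CC(C)(C)O3)co1 | intermediate
11 | 2-diazo-1-[5-(2,2-dimethyl-2H-chromen-6-yl)-4-oxo-4H-pyran-2-yl]ethan-1-one | [N-]=[N+]=CC(=O)c1cc(=O)c(-c2ccc3c(c2)C=CC(C)(C)O3)co1 | intermediate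
12 | 1-bromo-3-methylbut-2-ene | CC(C)=CCBr | starting material
13 | ethynylmagnesium bromide | C#C[Mg]Br | starting material
14 | 5-methylhex-4-en-1-yne | C#CCC=C(C)C | intermediate
15 | (5-methylhex-4-en-1-yn-1-yl)lithium (not isolated) | [Li]C#CCC=C(C)C | intermediate
16 | lithium 5-methylhex-4-en-1-yn-1-olate (not isolated) | [Li]OC#CCC=C(C)C | intermediate
17 | triisopropyl[(5-methylhex-4-en-1-yn-1-yl)oxy]silane | CC(C)=CCC#CO[Si](C(C)C)(C(C)C)C(C)C | intermediate
18 | [5-(2,2-dimethyl-2H-chromen-6-yl)-4-oxo-4H-pyran-2-yl]ketene (not isolated) | O=C=Cc1cc(=O)c(-c2ccc3c(c2)C=CC(C)(C)O3)co1 | intermediate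
19 | 4-[5-(2,2-dimethyl-2H-chromen-6-yl)-4-oxo-4H-pyran-2-yl]-2-(3-methylbut-2-en-1-yl)-3-(triisopropylsilyloxy)cyclobut-2-en-1-one, racemic (not isolated) | O=C1C(CC=C(C)C)=C(O[Si](C(C)C)(C(C)C)C(C)C)C1c1cc(=O)c(-c2ccc3c(c2)C=CC(C)(C)O3)co1 | intermediate
20 | (E)-4-[5-(2,2-dimethyl-2H-chromen-6-yl)-4-oxo-4H-pyran-2-yl]-2-(3-methylbut-2-en-1-yl)-3-(triisopropylsilyloxy)buta-1,3-dien-1-one, pyranyl cis to the ketene carbon (not isolated) | O=C=C(CC=C(C)C)/C(O[Si](C(C)C)(C(C)C)C(C)C)=C\c1cc(=O)c(-c2ccc3c(c2)C=CC(C)(C)O3)co1 | intermediate
21 | 3-(2,2-dimethyl-2H-chromen-6-yl)-6-(3-methylbut-2-en-1-yl)-7-(triisopropylsilyloxy)-4aH-chromene-4,5-dione, racemic (not isolated) | O=C1C(CC=C(C)C)=C(O[Si](C(C)C)(C(C)C)C(C)C)C=C2OC=C(c3ccc4c(c3)C=CC(C)(C)O4)C(=O)C12 | intermediate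
22 | 3-(2,2-dimethyl-2H-chromen-6-yl)-5-hydroxy-6-(3-methylbut-2-en-1-yl)-7-(triisopropylsilyloxy)-4H-chromen-4-one | CC(C)=CCc1c(O[Si](C(C)C)(C(C)C)C(C)C)cc2occ(-c3ccc4c(c3)C=CC(C)(C)O4)c(=O)c2c1O | intermediate
23 | isochandalone | CC(C)=CCc1c(O)cc2occ(-c3ccc4c(c3)C=CC(C)(C)O4)c(=O)c2c1O | target

## Step count and least certain steps

Total step count: 11. Longest linear sequence: 7 steps (5 → 6 → 7 → 8 → 9 → 11 → 22 → 23, steps 3, 4, 5, 6, 7, 10 and 11; the branch from 1 through steps 1, 2, 5, 6, 7, 10 and 11 is equally long).

**Step 10 (key step).** The most likely failure is in the photochemical stage. The diazo ketone absorbs only weakly in the visible, and if shorter wavelengths are needed, the chromene (reversible ring opening to an ortho-quinone methide) and the arylpyranone compete for the light. Ketene 18 may also be lost by dimerisation before it meets 17. A slow 6π closure onto the pyranone would show up as accumulation of 19. The fallback removes light from the route and makes the same ketene in the ground state. It sets out from 11: a silver-catalysed Wolff rearrangement (PhCO2Ag, Et3N, THF/H2O) should give the homologous acid 2-[5-(2,2-dimethyl-2H-chromen-6-yl)-4-oxo-4H-pyran-2-yl]acetic acid F1. 1-Chloro-N,N,2-trimethylprop-1-en-1-amine in CH2Cl2 at 0 °C should convert it under neutral conditions into 2-[5-(2,2-dimethyl-2H-chromen-6-yl)-4-oxo-4H-pyran-2-yl]acetyl chloride F2. Slow addition of Et3N to F2 and 17 in toluene should then generate ketene 18 by dehydrochlorination, where the fallback comes back to the route (18 to 19, then 80 to 110 °C to 22).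

**Step 7.** The diazoalkane may add as a 1,3-dipole to the electron-poor C2=C3 bond of the pyranone, or attack the carbonate carbonyl of 10 and return an ethyl ester. The fallback uses no diazoalkane and puts the diazo group on by diazo transfer. It sets out from 9: amide coupling (MeNHOMe·HCl, EDC·HCl, i-Pr2NEt, CH2Cl2) should give the Weinreb amide 5-(2,2-dimethyl-2H-chromen-6-yl)-N-methoxy-N-methyl-4-oxo-4H-pyran-2-carboxamide F3. MeMgBr in THF at −78 °C should give the methyl ketone 2-acetyl-5-(2,2-dimethyl-2H-chromen-6-yl)-4H-pyran-4-one F4. Trifluoroacetylation of its lithium enolate (LiN(SiMe3)2, CF3CO2CH2CF3, THF, −78 °C) should give the diketone 1-[5-(2,2-dimethyl-2H-chromen-6-yl)-4-oxo-4H-pyran-2-yl]-4,4,4-trifluorobutane-1,3-dione F5, which is not isolated. Detrifluoroacetylative diazo transfer (MsN3, Et3N, H2O, MeCN) should then return to the route at 11.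

**Step 5.** The pyranone triflate may lose its sulfonyl group to the aqueous base (S–O cleavage back to 6), or the ring may be opened by hydroxide before transmetalation. The fallback is a base-free Stille coupling. It sets out from 3: bromine–lithium exchange and stannylation (n-BuLi, THF, −78 °C; Bu3SnCl) should give tributyl(2,2-dimethyl-2H-chromen-6-yl)stannane F6. Coupling with 7 (Pd(PPh3)4, LiCl, 1,4-dioxane, 90 °C) comes back to the route at 8.

**Step 9.** Oxygen transfer to the acetylide may be incomplete, the doubly activated CH2 between alkyne and alkene may be deprotonated (isomerisation to an allene), or the ynolate may be silylated on carbon. The fallback builds the ynolate by carbon migration instead of acetylide oxidation. It sets out from 12: palladium-catalysed alkoxycarbonylation (CO, EtOH, Pd(PPh3)2Cl2, i-Pr2NEt) should give ethyl 4-methylpent-3-enoate F7. Kowalski ester homologation (LiCHBr2 from CH2Br2 and lithium 2,2,6,6-tetramethylpiperidide, THF, −78 °C; LiN(SiMe3)2) should pass through the lithium enolate of 1,1-dibromo-5-methylhex-4-en-2-one F8. Bromine–lithium exchange with n-BuLi and warming should then induce the rearrangement to ynolate 16, where the fallback comes back to the route (silylation to 17 as in step 9).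

## Further compounds

F1 | step 10 | 2-[5-(2,2-dimethyl-2H-chromen-6-yl)-4-oxo-4H-pyran-2-yl]acetic acid | O=C(O)Cc1cc(=O)c(-c2ccc3c(c2)C=CC(C)(C)O3)co1
F2 | step 10 | 2-[5-(2,2-dimethyl-2H-chromen-6-yl)-4-oxo-4H-pyran-2-yl]acetyl chloride | O=C(Cl)Cc1cc(=O)c(-c2ccc3c(c2)C=CC(C)(C)O3)co1
F3 | step 7 | 5-(2,2-dimethyl-2H-chromen-6-yl)-N-methoxy-N-methyl-4-oxo-4H-pyran-2-carboxamide | CON(C)C(=O)c1cc(=O)c(-c2ccc3c(c2)C=CC(C)(C)O3)co1
F4 | step 7 | 2-acetyl-5-(2,2-dimethyl-2H-chromen-6-yl)-4H-pyran-4-one | CC(=O)c1cc(=O)c(-c2ccc3c(c2)C=CC(C)(C)O3)co1
F5 | step 7 | 1-[5-(2,2-dimethyl-2H-chromen-6-yl)-4-oxo-4H-pyran-2-yl]-4,4,4-trifluorobutane-1,3-dione | O=C(CC(=O)C(F)(F)F)c1cc(=O)c(-c2ccc3c(c2)C=CC(C)(C)O3)co1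
F6 | step 5 | tributyl(2,2-dimethyl-2H-chromen-6-yl)stannane | CCCC[Sn](CCCC)(CCCC)c1ccc2c(c1)C=CC(C)(C)O2
F7 | step 9 | ethyl 4-methylpent-3-enoate | CCOC(=O)CC=C(C)C
F8 | step 9 | lithium 1,1-dibromo-5-methylhexa-1,4-dien-2-olate | [Li]OC(CC=C(C)C)=C(Br)Br
A1 | alternative 1 | 3-iodo-5,7-bis(methoxymethoxy)-6-(3-methylbut-2-en-1-yl)-4H-chromen-4-one | COCOc1cc2occ(I)c(=O)c2c(OCOC)c1CC=C(C)C
A2 | alternative 1 | 3-(2,2-dimethyl-2H-chromen-6-yl)-5,7-bis(methoxymethoxy)-6-(3-methylbut-2-en-1-yl)-4H-chromen-4-one | COCOc1cc2occ(-c3ccc4c(c3)C=CC(C)(C)O4)c(=O)c2c(OCOC)c1CC=C(C)C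
A3 | alternative 2 | (E)-3-(2,2-dimethyl-2H-chromen-6-yl)-1-[6-hydroxy-2,4-bis(methoxymethoxy)-3-(3-methylbut-2-en-1-yl)phenyl]prop-2-en-1-one | COCOc1cc(O)c(C(=O)/C=C/c2ccc3c(c2)C=CC(C)(C)O3)c(OCOC)c1CC=C(C)C
A4 | alternative 3 | 3-(2,2-dimethyl-2H-chromen-6-yl)-5,7-dihydroxy-4H-chromen-4-one | O=c1c(-c2ccc3c(c2)C=CC(C)(C)O3)coc2cc(O)cc(O)c12
A5 | alternative 3 | 3-(2,2-dimethyl-2H-chromen-6-yl)-5-hydroxy-7-(2-methylbut-3-en-2-yloxy)-4H-chromen-4-one | C=CC(C)(C)Oc1cc(O)c2c(=O)c(-c3ccc4c(c3)C=CC(C)(C)O4)coc2c1
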